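**Assumption:** the target SMILES has no stereocentre and no stereogenic double bond, so "single enantiomer" is moot and the achiral compound is made. Compounds 4 and 5 carry a racemic acetal centre in a temporary protecting group only.

## Retrosynthetic overview

1. Target ⇐ its 7,4′-bis(MOM) ether, by final acetal cleavage.
2. The C3–C1′ bond and the pyranone C ring are disconnected together (new step): an o-hydroxyaryl enaminone (A ring plus C2/C3/C4) and a prenylated p-quinone monoketal (B ring as a phenoxenium synthon; its C=O becomes 2′-OH, its ketal becomes 5′-OMe).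
3. Quinone monoketal ⇐ PhI(OAc)2/MeOH dearomatisation of a 2-prenyl-4-methoxyphenol ⇐ directed ortho-metalation/prenylation between two acetal oxygens ⇐ isovanillin (Baeyer–Villiger).
4. Enaminone ⇐ 2,4-dihydroxyacetophenone (mono-MOM, then DMF-DMA).
5. Ring order: A and B rings are purchased as benzenoids (B is transiently dearomatised); the only ring formed is the pyranone C ring, in the key step.

## Route

**Step 1**
Reactants: 1 isovanillin (3-hydroxy-4-methoxybenzaldehyde)
Product: 2 4-methoxy-3-(methoxymethoxy)benzaldehyde
Conditions: MOMCl, i-Pr2NEt, CH2Cl2, 0 °C → rt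
Reagents that add atoms: chloromethyl methyl ether (MOMCl), COCCl
Why: Williamson-type O-alkylation of the only phenol gives the MOM ether; the aldehyde is untouched.

**Step 2**
Reactants: 2 4-methoxy-3-(methoxymethoxy)benzaldehyde
Product: 3 4-methoxy-3-(methoxymethoxy)phenol
Conditions: mCPBA, NaHCO3, CH2Cl2, rt; then K2CO3, MeOH, rt
Reagents that add atoms: mCPBA, O=C(OO)c1cccc(Cl)c1 (one O)
Why: Baeyer–Villiger (Dakin-type) oxidation of an electron-rich benzaldehyde proceeds by aryl migration to the aryl formate, which is methanolysed; the MOM ether survives buffered peracid.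

**Step 3**
Reactants: 3 4-methoxy-3-(methoxymethoxy)phenol
Product: 4 4-(1-ethoxyethoxy)-1-methoxy-2-(methoxymethoxy)benzene (racemic acetal)
Conditions: ethyl vinyl ether, PPTS (5 mol %), CH2Cl2, rt
Reagents that add atoms: ethyl vinyl ether, C=COCC
Why: Acid-catalysed addition of the phenol to the enol ether gives a 1-ethoxyethyl (EE) acetal, which is a second lithiation director and far more acid-labile than MOM, so it can be removed selectively later.

**Step 4**
Reactants: 4 4-(1-ethoxyethoxy)-1-methoxy-2-(methoxymethoxy)benzene
Product: 5 1-(1-ethoxyethoxy)-4-methoxy-3-(methoxymethoxy)-2-(3-methylbut-2-en-1-yl)benzene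
Conditions: n-BuLi, THF, 0 °C; CuBr·SMe2, −78 °C; prenyl bromide, −78 °C → rt
Reagents that add atoms: prenyl bromide, CC(C)=CCBr
Why: Directed ortho-metalation occurs at the carbon flanked by both acetal oxygens (cooperative 1,3-directing effect, and the only open ortho site of the OMOM group), and copper-mediated SN2 allylation of the aryl metal gives the linear prenyl arene.

**Step 5**
Reactants: 5 1-(1-ethoxyethoxy)-4-methoxy-3-(methoxymethoxy)-2-(3-methylbut-2-en-1-yl)benzene
Product: 6 4-methoxy-3-(methoxymethoxy)-2-(3-methylbut-2-en-1-yl)phenol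
Conditions: PPTS (10 mol %), MeOH, rt
Reagents that add atoms: none
Why: Mild acetal methanolysis cleaves the EE ether selectively over the aryl MOM ether and is too weak to cyclise the o-prenylphenol.

**Step 6**
Reactants: 6 4-methoxy-3-(methoxymethoxy)-2-(3-methylbut-2-en-1-yl)phenol
Product: 7 4,4-dimethoxy-3-(methoxymethoxy)-2-(3-methylbut-2-en-1-yl)cyclohexa-2,5-dien-1-one
Conditions: PhI(OAc)2, NaHCO3, MeOH, 0 °C, 15 min; used at once
Reagents that add atoms: methanol, CO
Why: Hypervalent-iodine oxidative dearomatisation of a p-methoxyphenol, with methanol trapping the phenoxenium at the OMe-bearing para carbon, gives the p-quinone monoketal; the isolated alkene and MOM group tolerate the brief buffered conditions.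

**Step 7**
Reactants: 8 1-(2,4-dihydroxyphenyl)ethan-1-one (2,4-dihydroxyacetophenone)
Product: 9 1-[2-hydroxy-4-(methoxymethoxy)phenyl]ethan-1-one
Conditions: MOMCl (1.1 equiv), K2CO3, acetone, rt
Reagents that add atoms: chloromethyl methyl ether (MOMCl), COCCl
Why: Chemoselective O-alkylation of the 4-OH works because the 2-OH is deactivated by its hydrogen bond to the ketone.

**Step 8**
Reactants: 9 1-[2-hydroxy-4-(methoxymethoxy)phenyl]ethan-1-one
Product: 10 (E)-3-(dimethylamino)-1-[2-hydroxy-4-(methoxymethoxy)phenyl]prop-2-en-1-one
Conditions: DMF-DMA, toluene, 90 °C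
Reagents that add atoms: N,N-dimethylformamide dimethyl acetal, COC(OC)N(C)C
Why: Condensation of the methyl ketone with DMF-DMA gives the E-enaminone, the standard precursor of 3-substituted chromones.

**Step 9 (key step)**
Reactants: 10 (E)-3-(dimethylamino)-1-[2-hydroxy-4-(methoxymethoxy)phenyl]prop-2-en-1-one; 7 4,4-dimethoxy-3-(methoxymethoxy)-2-(3-methylbut-2-en-1-yl)cyclohexa-2,5-dien-1-one (1.3 equiv)
Product: 11 3-[2-hydroxy-5-methoxy-4-(methoxymethoxy)-3-(3-methylbut-2-en-1-yl)phenyl]-7-(methoxymethoxy)-4H-chromen-4-one
Conditions: (CF3)2CHOH/CH2Cl2 (4:1), 0 °C → rt, 3 h; no metal, no added acid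
Reagents that add atoms: none (MeOH and Me2NH are lost)
Why: Proposed new method: a metal-free domino "phenoxenium α-arylation / cyclo-deamination" in which HFIP ionises ketal 7 to its 4-methoxyphenoxenium-type oxocarbenium ion, the nucleophilic α-carbon of enaminone 10 attacks the only unsubstituted carbon ortho to the carbonyl (C6; C2 is blocked by prenyl) in an SN2′ sense, loss of MeOH and tautomerisation rearomatise the B ring (C=O → 2′-OH, ketal → 5′-OMe), and the resulting iminium/α-aryl enaminone is captured by the pre-organised salicyl OH with loss of Me2NH (the same closure that ends the deoxybenzoin/DMF-DMA isoflavone synthesis) in preference to the new 2′-OH (which would need a 5-endo closure on the neutral enaminone), so the C3–C1′ bond and the pyranone ring form in one operation without 2′-O protection; the closest known reaction types are acid/HFIP-promoted SN2′ couplings of quinone monoketals with arenes and alkenes and the electrophile-triggered domino cyclisation of o-hydroxyaryl enaminones to 3-substituted chromones.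

**Step 10**
Reactants: 11 3-[2-hydroxy-5-methoxy-4-(methoxymethoxy)-3-(3-methylbut-2-en-1-yl)phenyl]-7-(methoxymethoxy)-4H-chromen-4-one
Product: 12 piscisoflavone A, 3-[2,4-dihydroxy-5-methoxy-3-(3-methylbut-2-en-1-yl)phenyl]-7-hydroxy-4H-chromen-4-one
Conditions: 3 M aq. HCl/MeOH (1:9), 45 °C, 1–2 h (monitored)
Reagents that add atoms: none
Why: Acid-catalysed acetal methanolysis removes both aryl MOM ethers under conditions mild enough to leave a prenyl group flanked by two phenols uncyclised; there are no stereocentres to set or scramble.

## Compound list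

1 | isovanillin (3-hydroxy-4-methoxybenzaldehyde) | COc1ccc(C=O)cc1O | starting material
2 | 4-methoxy-3-(methoxymethoxy)benzaldehyde | COCOc1cc(C=O)ccc1OC | intermediate
3 | 4-methoxy-3-(methoxymethoxy)phenol | COCOc1cc(O)ccc1OC | intermediate
4 | 4-(1-ethoxyethoxy)-1-methoxy-2-(methoxymethoxy)benzene (racemic acetal) | CCOC(C)Oc1ccc(OC)c(OCOC)c1 | intermediate
5 | 1-(1-ethoxyethoxy)-4-methoxy-3-(methoxymethoxy)-2-(3-methylbut-2-en-1-yl)benzene (racemic acetal) | CCOC(C)Oc1ccc(OC)c(OCOC)c1CC=C(C)C | intermediate
6 | 4-methoxy-3-(methoxymethoxy)-2-(3-methylbut-2-en-1-yl)phenol | COCOc1c(CC=C(C)C)c(O)ccc1OC | intermediate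
7 | 4,4-dimethoxy-3-(methoxymethoxy)-2-(3-methylbut-2-en-1-yl)cyclohexa-2,5-dien-1-one | COCOC1=C(CC=C(C)C)C(=O)C=CC1(OC)OC | intermediate
8 | 1-(2,4-dihydroxyphenyl)ethan-1-one | CC(=O)c1ccc(O)cc1O | starting material
9 | 1-[2-hydroxy-4-(methoxymethoxy)phenyl]ethan-1-one | CC(=O)c1ccc(OCOC)cc1O | intermediate
10 | (E)-3-(dimethylamino)-1-[2-hydroxy-4-(methoxymethoxy)phenyl]prop-2-en-1-one | CN(C)/C=C/C(=O)c1ccc(OCOC)cc1O | intermediate
11 | 3-[2-hydroxy-5-methoxy-4-(methoxymethoxy)-3-(3-methylbut-2-en-1-yl)phenyl]-7-(methoxymethoxy)-4H-chromen-4-one | COCOc1ccc2c(c1)occ(-c1cc(OC)c(OCOC)c(CC=C(C)C)c1O)c2=O | intermediate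
12 | piscisoflavone A | COc1cc(-c2coc3cc(O)ccc3c2=O)c(O)c(CC=C(C)C)c1O | target

## Summary

**Total steps:** 10.
**Longest linear sequence:** 8 (steps 1–6, 9, 10 from isovanillin); the A-ring branch is 2 steps (7, 8).

**Three steps most likely to fail**

1. **Step 9 (proposed new domino coupling).** Risks are closure through the new 2′-OH to give a 3-aroylbenzofuran, conjugate ("meta") addition to the dienone, and loss of the vinylogous MOM ester of 7 in HFIP. Fallback (known chemistry): cyclise 10 with I2 to 3-iodo-7-(methoxymethoxy)chromone and run a Suzuki–Miyaura coupling with [5-methoxy-2,4-bis(methoxymethoxy)-3-prenylphenyl]boronic acid. That boronic acid comes from the bis-MOM analogue of 5 by a second ortho-lithiation and B(OMe)3 quench. Then apply step 10.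

2. **Step 6 (oxidative dearomatisation of a prenyl-bearing phenol to a sensitive ketal).** Risks are attack of the iodine(III) reagent on the alkene and lability of 7. Fallback: oxidise the prenyl-free phenol 3 instead (skipping steps 3–5), couple as in step 9, and introduce the prenyl group afterwards. This uses 2′-O-(1,1-dimethylpropargyl)ation, Lindlar semi-hydrogenation and thermal aromatic Claisen rearrangement; C3′ is the only free ortho position of the 2′-oxygen.

3. **Step 10 (acidic MOM removal next to an o-prenylresorcinol).** The risk is acid-catalysed cyclisation to the 2,2-dimethylchroman. Fallback: change the protecting-group strategy to fluoride-labile SEM ethers on both oxygens (SEMCl in steps 1 and 7; same lithiation behaviour) and unmask at the end with TBAF in THF/DMPU, so no Brønsted acid meets the free prenylated phenol.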